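**Retrosynthetic overview**
1. Target ⇒ 3,4-dimethoxybenzaldehyde + the C4,C6-diol (either C6 epimer): the ester C–O bond and the C6 configuration are made together in a stereoconvergent samarium-catalysed redox esterification (key step).
2. Diol ⇒ trans-fused bicyclic hydroxy ketone by isopropyl–cerium addition to the C4 ketone (sets C4).
3. Seven-membered ring ⇒ ring-closing metathesis of an allyl and a 2-methylallyl arm (forms C8=C9).
4. C1 quaternary centre and C5–C6 bond ⇒ one-pot copper-catalysed asymmetric conjugate methylation/aldol of 3-allylcyclopent-2-enone with 3-methylbut-3-enal.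
5. Ring order: the five-membered ring is bought in, the seven-membered ring is closed by metathesis. Labels C1–C10 are daucane numbering (C1 quaternary C–CH3, C4 isopropyl carbinol, C5 ring-fusion CH, C6 ester carbon, C8=C9 alkene); systematic names use azulene numbering.

The ligand enantiomer in step 3 is the one that gives the (R)-configured quaternary carbon; the sense is checked in the first run.

**Step 1**
Reactants: 1 3-ethoxycyclopent-2-en-1-one; 2 allylmagnesium bromide
Product: 4 3-(prop-2-en-1-yl)cyclopent-2-en-1-one, via 3-ethoxy-1-(prop-2-en-1-yl)cyclopent-2-en-1-ol 3 (not isolated)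
Conditions: 2 (1.3 equiv), THF, 0 °C; then 1 M HCl, 0 °C
Reagents that add atoms: allylmagnesium bromide (2), C=CC[Mg]Br
Why: 1,2-addition of the allyl Grignard reagent to the vinylogous ester followed by acid hydrolysis with carbonyl transposition (Stork–Danheiser sequence) gives the 3-substituted enone; no stereocentre is formed.

**Step 2**
Reactants: 5 3-methylbut-3-en-1-ol
Product: 6 3-methylbut-3-enal
Conditions: Dess–Martin periodinane (1.1 equiv), NaHCO3, CH2Cl2, 0 °C; used at once as a cold solution
Reagents that add atoms: none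
Why: Dess–Martin oxidation of the primary alcohol stops at the aldehyde, and the buffered, cold, neutral conditions keep the β,γ-double bond out of conjugation.

**Step 3**
Reactants: 4 3-(prop-2-en-1-yl)cyclopent-2-en-1-one; 6 3-methylbut-3-enal; 7 trimethylaluminium
Product: 9 (2S,3R)-2-(1-hydroxy-3-methylbut-3-en-1-yl)-3-methyl-3-(prop-2-en-1-yl)cyclopentan-1-one (both epimers at the side-chain carbinol C6; 1'S major), via dimethylaluminium enolate 8 (not isolated)
Conditions: Cu(O2CC4H3S) (copper thiophene-2-carboxylate, 5 mol%), BINOL-derived N,N-bis(1-phenylethyl)phosphoramidite (10 mol%; the diastereomer with the BINOL axis opposite in descriptor to both phenylethyl centres, whichever enantiomer leads to the 3R enolate 8), Me3Al (1.4 equiv), Et2O, −30 °C; then 6 (1.5 equiv), −78 → −40 °C; aq. KNaC4H4O6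
Reagents that add atoms: trimethylaluminium (7), C[Al](C)C; 3-methylbut-3-enal (6), CC(=C)CC=O
Why: Copper-catalysed asymmetric conjugate addition of Me3Al sets the quaternary C1 under ligand control and gives the regiodefined enolate 8, whose Zimmerman–Traxler aldol addition to 6 occurs on the face anti to the larger allyl group (new C5–C6 bond cis to the methyl group), while C6 is left as an epimer mixture (anti aldol, 6S, major) because step 6 converges both epimers.

**Step 4**
Reactants: 9 (2S,3R)-2-(1-hydroxy-3-methylbut-3-en-1-yl)-3-methyl-3-(prop-2-en-1-yl)cyclopentan-1-one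
Product: 10 (3aS,8aR)-4-hydroxy-6,8a-dimethyl-2,3a,4,5,8,8a-hexahydroazulen-3(1H)-one (trans ring fusion; both epimers at the carbinol C6)
Conditions: second-generation Grubbs catalyst RuCl2(=CHPh)(PCy3)(H2IMes) (5 mol%), CH2Cl2 (5 mM), 40 °C; chromatography
Reagents that add atoms: none
Why: Ring-closing metathesis of the trans-disposed allyl and 2-methylallyl arms closes the seven-membered ring with the trisubstituted C8=C9 alkene without touching a stereocentre, and the minor cis-fused isomer from the other enolate face of step 3 is removed here.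

**Step 5**
Reactants: 10 (3aS,8aR)-4-hydroxy-6,8a-dimethyl-2,3a,4,5,8,8a-hexahydroazulen-3(1H)-one; 11 isopropylmagnesium chloride
Product: 12 (3R,3aS,8aR)-6,8a-dimethyl-3-(propan-2-yl)-1,2,3,3a,4,5,8,8a-octahydroazulene-3,4-diol (both epimers at the secondary carbinol C6; 4S major)
Conditions: CeCl3 (4 equiv), i-PrMgCl (4 equiv), THF, −78 → −20 °C; aq. NH4Cl
Reagents that add atoms: isopropylmagnesium chloride (11), CC(C)[Mg]Cl
Why: Organocerium 1,2-addition (Imamoto conditions) suppresses enolisation and reduction of the hindered ketone, and the isopropyl group enters the C4 carbonyl anti to the C5–C6 bond (on the H5 face), which places the new hydroxyl cis to C6 and to the angular methyl group.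

**Step 6**
Reactants: 12 (3R,3aS,8aR)-6,8a-dimethyl-3-(propan-2-yl)-1,2,3,3a,4,5,8,8a-octahydroazulene-3,4-diol; 13 3,4-dimethoxybenzaldehyde
Product: 16 (3R,3aS,4S,8aR)-3-hydroxy-6,8a-dimethyl-3-(propan-2-yl)-1,2,3,3a,4,5,8,8a-octahydroazulen-4-yl 3,4-dimethoxybenzoate, via hydroxy ketone 14 (not isolated), via tertiary veratrate 15 (not isolated)
Conditions: SmI2 (30 mol%) pre-stirred with 13 (5 equiv), THF, 23 → 40 °C; aq. NaHCO3
Reagents that add atoms: 3,4-dimethoxybenzaldehyde (13), COc1ccc(C=O)cc1OC
Why: Proposed new method: a stereoconvergent Oppenauer/Evans–Tishchenko redox esterification in which the trivalent samarium pinacolate formed from SmI2 and 13 first oxidises the C6 carbinol of either epimer by hydride transfer to 13 (giving 14), the samarium alkoxide of the tertiary C4 hydroxyl then adds to a second molecule of 13 and the hemiacetal delivers its hydride to the C6 ketone through a six-membered chair on the face of the C4 oxygen (sets 6S, O6 anti to O4, and forms the ester irreversibly as 15), and the acyl group finally shifts from the crowded tertiary oxygen to the adjacent C6 alkoxide through a samarium-bound orthoester to give 16; the closest known reaction types are the SmI2-catalysed Evans–Tishchenko anti-reduction of secondary β-hydroxy ketones, samarium-catalysed Meerwein–Ponndorf–Verley/Oppenauer hydride transfer and 1,3-acyl migration in diol monoesters, which have not been merged or shown on a tertiary aldol.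

**Compound list**
1 | 3-ethoxycyclopent-2-en-1-one | CCOC1=CC(=O)CC1 | starting material
2 | allylmagnesium bromide | C=CC[Mg]Br | starting material
3 | 3-ethoxy-1-(prop-2-en-1-yl)cyclopent-2-en-1-ol (racemic) | CCOC1=CC(O)(CC=C)CC1 | intermediate
4 | 3-(prop-2-en-1-yl)cyclopent-2-en-1-one | O=C1C=C(CC=C)CC1 | intermediate
5 | 3-methylbut-3-en-1-ol | CC(=C)CCO | starting material
6 | 3-methylbut-3-enal | CC(=C)CC=O | intermediate
7 | trimethylaluminium | C[Al](C)C | starting material
8 | dimethyl{[(3R)-3-methyl-3-(prop-2-en-1-yl)cyclopent-1-en-1-yl]oxy}alumane | C[Al](C)OC1=C[C@@](C)(CC=C)CC1 | intermediate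
9 | (2S,3R)-2-(1-hydroxy-3-methylbut-3-en-1-yl)-3-methyl-3-(prop-2-en-1-yl)cyclopentan-1-one (side-chain carbinol epimers, 1'S major) | OC(CC(C)=C)[C@H]1C(=O)CC[C@]1(C)CC=C | intermediate
10 | (3aS,8aR)-4-hydroxy-6,8a-dimethyl-2,3a,4,5,8,8a-hexahydroazulen-3(1H)-one (trans-fused; carbinol epimers, 4S major) | OC1CC(C)=CC[C@@]2(C)CCC(=O)[C@H]12 | intermediate
11 | isopropylmagnesium chloride | CC(C)[Mg]Cl | starting material
12 | (3R,3aS,8aR)-6,8a-dimethyl-3-(propan-2-yl)-1,2,3,3a,4,5,8,8a-octahydroazulene-3,4-diol (secondary carbinol epimers, 4S major) | OC1CC(C)=CC[C@@]2(C)CC[C@@](O)(C(C)C)[C@H]12 | intermediate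
13 | 3,4-dimethoxybenzaldehyde | COc1ccc(C=O)cc1OC | starting material
14 | (3R,3aR,8aR)-3-hydroxy-6,8a-dimethyl-3-(propan-2-yl)-2,3,3a,5,8,8a-hexahydroazulen-4(1H)-one | O=C1CC(C)=CC[C@@]2(C)CC[C@@](O)(C(C)C)[C@H]12 | intermediate
15 | (3R,3aS,4S,8aR)-4-hydroxy-6,8a-dimethyl-3-(propan-2-yl)-1,2,3,3a,4,5,8,8a-octahydroazulen-3-yl 3,4-dimethoxybenzoate | O[C@H]1CC(C)=CC[C@@]2(C)CC[C@@](OC(=O)c3ccc(OC)c(OC)c3)(C(C)C)[C@H]12 | intermediate
16 | (3R,3aS,4S,8aR)-3-hydroxy-6,8a-dimethyl-3-(propan-2-yl)-1,2,3,3a,4,5,8,8a-octahydroazulen-4-yl 3,4-dimethoxybenzoate | COc1ccc(C(=O)O[C@H]2CC(C)=CC[C@@]3(C)CC[C@@](O)(C(C)C)[C@H]23)cc1OC | target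

**Step count and risks**
Total step count: 6. Longest linear sequence: 5 steps (1, 3, 4, 5, 6); step 2 is a one-step side branch.

Steps most likely to fail:

Step 6 (the new reaction): the Oppenauer stage may be slow, the acyl shift may stop at 15, or 14 may open by retro-aldol cleavage. The fallback uses known chemistry, sets out from 12 and returns at 16. Dess–Martin periodinane with NaHCO3 oxidises only the secondary hydroxyl of both epimers of 12 to the hydroxy ketone 14. Hydroxyl-directed reduction with Me4NBH(OAc)3 in MeCN/AcOH at −20 °C then delivers hydride from the face of the C4 hydroxyl and gives the single anti diol (3R,3aS,4S,8aR)-6,8a-dimethyl-3-(propan-2-yl)-1,2,3,3a,4,5,8,8a-octahydroazulene-3,4-diol (jaeschkeanadiol) F1. 3,4-Dimethoxybenzoyl chloride, DMAP and pyridine acylate only its secondary hydroxyl to give 16.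

Step 3: the aluminium enolate may react poorly with the enolisable aldehyde, and the facial selectivity (allyl against methyl) is only moderate. The fallback sets out from 4 and returns at 9. The conjugate addition is run alone and enolate 8 is quenched with Me3SiOTf to give the isolable silyl enol ether trimethyl{[(3R)-3-methyl-3-(prop-2-en-1-yl)cyclopent-1-en-1-yl]oxy}silane F2. A BF3·OEt2-mediated Mukaiyama aldol addition of F2 to 6 at −78 °C (open transition state, no basic enolate in contact with the aldehyde) then gives 9, again as a C6 epimer mixture that step 6 accepts.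

Step 5: the β-hydroxy ketone may enolise or open by retro-aldol, and the secondary Grignard reagent may reduce the ketone. The fallback sets out from 10 and returns at 12. Isopropenylmagnesium bromide with CeCl3 (an sp2 nucleophile with no β-hydride to give) adds to the C4 ketone on the same face to give (3S,3aS,8aR)-6,8a-dimethyl-3-(prop-1-en-2-yl)-1,2,3,3a,4,5,8,8a-octahydroazulene-3,4-diol F3. Hydrogenation with RhCl(PPh3)3 and H2 in benzene saturates only the 1,1-disubstituted alkene and leaves the trisubstituted ring alkene, giving 12.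

**Further compounds**
F1 | step 6 | (3R,3aS,4S,8aR)-6,8a-dimethyl-3-(propan-2-yl)-1,2,3,3a,4,5,8,8a-octahydroazulene-3,4-diol (jaeschkeanadiol) | O[C@H]1CC(C)=CC[C@@]2(C)CC[C@@](O)(C(C)C)[C@H]12
F2 | step 3 | trimethyl{[(3R)-3-methyl-3-(prop-2-en-1-yl)cyclopent-1-en-1-yl]oxy}silane | C[Si](C)(C)OC1=C[C@@](C)(CC=C)CC1
F3 | step 5 | (3S,3aS,8aR)-6,8a-dimethyl-3-(prop-1-en-2-yl)-1,2,3,3a,4,5,8,8a-octahydroazulene-3,4-diol (secondary carbinol epimers) | OC1CC(C)=CC[C@@]2(C)CC[C@@](O)(C(C)=C)[C@H]12
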